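**Assumption:** The target SMILES has no stereocentre and no stereogenic double bond, so the compound is achiral and needs no enantiocontrol. The one sp3 stereocentre that appears on the way (in 4, 5, 10 and 11) is carried racemic and is erased on aromatisation. The 4-/5- NH tautomers of the imidazole are one compound.

## Retrosynthetic overview
1. O-Acetylcypholophine 14 ⇒ cypholophine 12 by O-acetylation in the last step.
2. Key step: both ring C–N bonds (N3–C4 and N1–C5) are cut at once, giving a formal [3+2] of an amidine (N–C–N) with a terminal propargylic acetate (C3). The ring methyl is the former terminal alkyne carbon. This replaces the usual diketone/aldehyde/NH3 or α-haloketone/amidine condensations.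
3. Propargylic acetate 5 ⇒ 3-arylpropanal 3 + ethynyl Grignard; 3 ⇒ 4-iodoveratrole 1 + allyl alcohol 2 (isomerising Heck).
4. Amidine 8 ⇒ δ-valerolactone 6, which supplies C2, the four-carbon chain and the free OH in one piece.
5. Ring order: the arene is bought, and the imidazole is the only ring formed (step 4).

## Route

Step 1
Reactants: 1 4-iodo-1,2-dimethoxybenzene (4-iodoveratrole); 2 prop-2-en-1-ol (allyl alcohol)
Product: 3 3-(3,4-dimethoxyphenyl)propanal
Conditions: Pd(OAc)2 (2 mol %), n-Bu4NCl (1.0 equiv), NaHCO3 (2.5 equiv), 2 (1.5 equiv), DMF, 45 °C, 16 h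
Reagents that add atoms: none
Why: In this Jeffery-type isomerising Heck reaction the aryl-Pd adds to the terminal alkene carbon, and β-hydride elimination/re-insertion toward the carbinol carbon releases the saturated aldehyde directly; no stereocentre is formed.

Step 2
Reactants: 3 3-(3,4-dimethoxyphenyl)propanal
Product: 5 rac-5-(3,4-dimethoxyphenyl)pent-1-yn-3-yl acetate, via bromomagnesium alkoxide 4 (not isolated)
Conditions: HC≡CMgBr (0.5 M in THF, 1.2 equiv), THF, −20 → 0 °C, 1 h; then Ac2O (2.0 equiv), DMAP (5 mol %), 0 °C → rt, 2 h; aq NH4Cl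
Reagents that add atoms: ethynylmagnesium bromide C#C[Mg]Br; acetic anhydride CC(=O)OC(C)=O
Why: Grignard 1,2-addition to the aldehyde is followed by in-flask O-acylation of the magnesium alkoxide; the new carbinol stereocentre is deliberately racemic because step 4 erases it.

Step 3
Reactants: 6 δ-valerolactone (tetrahydro-2H-pyran-2-one)
Product: 8 5-hydroxypentanimidamide hydrochloride, via 5-hydroxypentanamide 7 (not isolated)
Conditions: MeAl(Cl)NH2 (5 equiv, pre-formed from AlMe3 + NH4Cl, toluene, 0 °C → rt), toluene, 80 °C, 16 h; MeOH quench at 0 °C, filter, triturate with i-PrOH to remove NH4Cl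
Reagents that add atoms: ammonium chloride [NH4+].[Cl-]
Why: Weinreb-type aminolysis opens the lactone to the aluminium-bound hydroxy amide 7, and excess amino(chloro)methylaluminium exchanges the amide oxygen for NH (ester-to-amidine extension of the Garigipati amidine synthesis), so the chain OH is released from the ring and needs no protecting group.

Step 4
Reactants: 5 rac-5-(3,4-dimethoxyphenyl)pent-1-yn-3-yl acetate; 8 5-hydroxypentanimidamide hydrochloride
Product: 12 cypholophine (4-{4-[2-(3,4-dimethoxyphenyl)ethyl]-5-methyl-1H-imidazol-2-yl}butan-1-ol), via free amidine 9 (not isolated), via N-propargylamidine 10 (not isolated), via methyleneimidazoline 11 (not isolated)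
Conditions: 5 (1.0 equiv), 8 (1.5 equiv), CuI (10 mol %), 2,6-bis(4,5-dihydro-1,3-oxazol-2-yl)pyridine (achiral pybox, 12 mol %), iPr2NEt (4 equiv), degassed MeOH, 0 °C → rt, 16 h; then 60 °C, 4 h; aq NH3/EDTA work-up
Reagents that add atoms: none
Why: Proposed new method: Cu(I)/pybox and base convert the terminal propargylic acetate 5 into a copper acetylide that expels acetate to give an electrophilic Cu-allenylidene, the sp2 nitrogen of amidine 9 (kept at low concentration by the amidinium/iPr2NEt buffer to limit acyl transfer, methanolysis and catalyst poisoning) adds at the propargylic γ-carbon to give 10, Cu(I) then π-activates the regenerated terminal alkyne for Markovnikov 5-exo-dig attack by the second amidine nitrogen to give 11, and a base-mediated 1,3-prototropic shift aromatises 11 to 12, which erases the racemic stereocentre and turns the terminal alkyne carbon into the ring methyl; the closest known reaction types are the Cu-catalysed propargylic amination of aryl-, benzyl- and alkyl-substituted propargylic acetates, Cu-catalysed formal [3+2] annulations of propargylic esters with bis-nucleophiles, and the hydroamination–isomerisation of N-propargyl amidines and guanidines to imidazoles.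

Step 5
Reactants: 12 cypholophine
Product: 14 O-acetylcypholophine (4-{4-[2-(3,4-dimethoxyphenyl)ethyl]-5-methyl-1H-imidazol-2-yl}butyl acetate), via N,O-diacetate 13 (not isolated)
Conditions: Ac2O (3 equiv), pyridine (5 equiv), DMAP (5 mol %), CH2Cl2, 0 °C → rt, 2 h; then MeOH, rt, 1 h
Reagents that add atoms: acetic anhydride CC(=O)OC(C)=O
Why: DMAP-catalysed acylation esterifies the primary alcohol, and the N-acetyl group of 13 is an activated imidazolide that methanol cleaves selectively at rt while the primary alkyl acetate stays intact; no stereocentre is involved.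

## Compound list
1 | 4-iodo-1,2-dimethoxybenzene | COc1ccc(I)cc1OC | starting material
2 | prop-2-en-1-ol (allyl alcohol) | C=CCO | starting material
3 | 3-(3,4-dimethoxyphenyl)propanal | COc1ccc(CCC=O)cc1OC | intermediate
4 | bromomagnesium 5-(3,4-dimethoxyphenyl)pent-1-yn-3-olate (racemic, not isolated) | COc1ccc(CCC(O[Mg]Br)C#C)cc1OC | intermediate
5 | rac-5-(3,4-dimethoxyphenyl)pent-1-yn-3-yl acetate | COc1ccc(CCC(OC(C)=O)C#C)cc1OC | intermediate
6 | δ-valerolactone (tetrahydro-2H-pyran-2-one) | O=C1CCCCO1 | starting material
7 | 5-hydroxypentanamide (aluminium-bound in the flask, drawn neutral, not isolated) | NC(=O)CCCCO | intermediate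
8 | 5-hydroxypentanimidamide hydrochloride | Cl.NC(=N)CCCCO | intermediate
9 | 5-hydroxypentanimidamide, free base (not isolated) | NC(=N)CCCCO | intermediate
10 | rac-N-[5-(3,4-dimethoxyphenyl)pent-1-yn-3-yl]-5-hydroxypentanimidamide (not isolated) | COc1ccc(CCC(NC(=N)CCCCO)C#C)cc1OC | intermediate
11 | rac-4-{4-[2-(3,4-dimethoxyphenyl)ethyl]-5-methylidene-4,5-dihydro-1H-imidazol-2-yl}butan-1-ol (not isolated) | COc1ccc(CCC2N=C(CCCCO)NC2=C)cc1OC | intermediate
12 | cypholophine, 4-{4-[2-(3,4-dimethoxyphenyl)ethyl]-5-methyl-1H-imidazol-2-yl}butan-1-ol | COc1ccc(CCc2nc(CCCCO)[nH]c2C)cc1OC | intermediate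
13 | 4-{1-acetyl-4-[2-(3,4-dimethoxyphenyl)ethyl]-5-methyl-1H-imidazol-2-yl}butyl acetate (not isolated) | COc1ccc(CCc2nc(CCCCOC(C)=O)n(C(C)=O)c2C)cc1OC | intermediate
14 | O-acetylcypholophine, 4-{4-[2-(3,4-dimethoxyphenyl)ethyl]-5-methyl-1H-imidazol-2-yl}butyl acetate (achiral) | COc1ccc(CCc2nc(CCCCOC(C)=O)[nH]c2C)cc1OC | target

## Step count
- **Total step count:** 5.
- **Longest linear sequence:** 4 steps (1 → 2 → 4 → 5). Step 3 is the convergent branch.

## Three steps most likely to fail

**Step 4 (highest risk).**
- The alkyl-substituted Cu-allenylidene may lose a proton to give the enyne.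
- The amidine or the imidazole product may bind copper or be propargylated twice.
- Acetate 5 may be deacetylated before it ionises.

The fallback sets out from 3 and comes back to the route at 10. It makes the propargylic C–N bond by imine addition instead of propargylic substitution. Aldehyde 3 is condensed with racemic tert-butanesulfinamide (Ti(OEt)4, THF) to give (E)-N-[3-(3,4-dimethoxyphenyl)propylidene]-2-methylpropane-2-sulfinamide F1. Ethynylmagnesium bromide adds to it to give N-[5-(3,4-dimethoxyphenyl)pent-1-yn-3-yl]-2-methylpropane-2-sulfinamide F2. HCl in MeOH then removes the sulfinyl group to give 5-(3,4-dimethoxyphenyl)pent-1-yn-3-amine hydrochloride F3. Heating this salt with 8 and Et3N in EtOH (classical amidine exchange with loss of ammonia) gives 10. AgOTf (5 mol %) or Cs2CO3 closes 10 in the same pot through 11 to 12, and this irreversible ring closure pulls the exchange equilibrium forward.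

**Step 3.**
- The one-pot lactone-to-amidine conversion may stop at the hydroxy amide.
- The very polar salt may be hard to free from aluminium residues and NH4Cl.

The fallback sets out from 6 and comes back at 9. It activates the carbonyl by O-alkylation instead of by aluminium. Lactone 6 is opened with NH3 in MeOH to 7, which is isolated here. Et3O·BF4 in CH2Cl2 alkylates the amide oxygen to give ethyl 5-hydroxypentanimidate tetrafluoroborate F4. NH3 in MeOH converts this to 5-hydroxypentanimidamide tetrafluoroborate F5. That salt is used in place of 8 in step 4, where iPr2NEt frees 9.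

**Step 1.**
- The branched 2-arylpropanal isomer may form.
- The product aldehyde may undergo aldol condensation under the basic Heck conditions.

The fallback sets out from 1 and comes back at 3. It fixes the regiochemistry with an acrylate and then adjusts the oxidation state. Heck coupling of 1 with methyl acrylate (Pd(OAc)2, P(o-tol)3, NaOAc, DMF, 100 °C) gives methyl (E)-3-(3,4-dimethoxyphenyl)prop-2-enoate F6. Hydrogenation (H2, Pd/C, EtOAc) gives methyl 3-(3,4-dimethoxyphenyl)propanoate F7. DIBAL-H in toluene at −78 °C reduces this ester to 3.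

## Further compounds
F1 | step 4 | (E)-N-[3-(3,4-dimethoxyphenyl)propylidene]-2-methylpropane-2-sulfinamide (racemic at S) | COc1ccc(CC/C=N/S(=O)C(C)(C)C)cc1OC
F2 | step 4 | N-[5-(3,4-dimethoxyphenyl)pent-1-yn-3-yl]-2-methylpropane-2-sulfinamide (racemic) | COc1ccc(CCC(NS(=O)C(C)(C)C)C#C)cc1OC
F3 | step 4 | 5-(3,4-dimethoxyphenyl)pent-1-yn-3-amine hydrochloride (racemic) | Cl.COc1ccc(CCC(N)C#C)cc1OC
F4 | step 3 | ethyl 5-hydroxypentanimidate tetrafluoroborate | CCOC(=[NH2+])CCCCO.F[B-](F)(F)F
F5 | step 3 | 5-hydroxypentanimidamide tetrafluoroborate | NC(=[NH2+])CCCCO.F[B-](F)(F)F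
F6 | step 1 | methyl (E)-3-(3,4-dimethoxyphenyl)prop-2-enoate | COC(=O)/C=C/c1ccc(OC)c(OC)c1
F7 | step 1 | methyl 3-(3,4-dimethoxyphenyl)propanoate | COC(=O)CCc1ccc(OC)c(OC)c1
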